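The eta run carried 0.74 equiv of coupling partner against the substrate. The theta run, with more partner, is the flask asked about.

| flask | substrate | coupling partner | remark | time |
|---|---|---|---|---|
| theta | 0.10 M | 1.1 equiv | the very flask that is asked about, followed so far |  |
| eta | 0.10 M | 0.74 equiv | run made earlier |  |
| flask | 0.10 M | 1.10 equiv |  | 80 min |

| run | time / min | target / % |
|---|---|---|
| theta | 0.333 | 9.7 |
| theta | 1.33 | 24.6 |
| theta | 4.00 | 9.2 |
| theta | 15.0 | 0.7 |
| eta | 0.500 | 12.6 |
| eta | 2.50 | 11.7 |
| eta | 12.0 | 1.4 |
| eta | 60.0 | 2.5 |

(standard deviation of a reading: 1 percentage point)

- time up to 80 min at which target stands highest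
- the amount of target, in percent of the substrate charged, at that time

Target rises and falls in both runs, and in theta it falls between 1.33 min and 4.00 min with a rate constant of 0.368 min⁻¹. Two of us read this differently.

The racer divides theta's early rise, 0.291 min⁻¹ as a fraction of the charge, by that constant. Time drops out and leaves 79.1%, the level at which feed balances loss. The racer therefore holds that height follows speed and that a crest well above the reading hides before 4.00 min.

The counter answers that the feed draws on a finite charge. The counter takes theta's best reading, 24.6%, as the crest yield, the highest target as a fraction of the charge of the limiting reagent. In theta that reagent is the substrate. In eta it is the coupling partner, so the rule expects a crest of 18.2% there.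

As a test, the counter carries eta's reading at 2.50 min back to 1.33 min along the same fall, which gives 18.0%. That reading carries its scatter of 1 percentage point, magnified by the carrying back.

I side with the counter and expect about 24.6% near 1.33 min. The forecast, a little higher, gives 25.5% at 1.4 min, because the reading “sits almost on the crest”.

The flask reaches 23.6% at 1.25 min, far lower than the racer's level.

    substrate + coupling partner → intermediate (k = 1.10 L mol⁻¹ s⁻¹)
    intermediate ⇌ target (K = 1.50, k = 0.0140 s⁻¹)
    target ⇌ isomer of the product (K = 19.0, k = 0.0110 s⁻¹)
    intermediate → decomposed reagent (k = 0.00690 s⁻¹)

In the flask the substrate's half-life by coupling, 0.095 min, is shorter than the 0.83 min forward half-life of intermediate going to target at 0.132 min, and a neighbour at the same substrate concentration with 0.440 equiv of partner reckons by the crest yield to 10.8% and reaches 11.3%. The racer's view holds in direction in the dilute neighbour with 0.025 M of substrate at the same equivalents, where the feed is a quarter as fast and the crest reaches 18.3%, lower than the flask's 23.6%, though by a factor of just 1.29.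

Readings and results were computed with constants of no real substance.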